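**Plan**
- Retrosynthesis: first the O–Si bond at O6 and the C4–S helper (the C3=C4 bond comes from a sulfoxide elimination) are cut. The key cut then takes the two-carbon unit C3–C4 out of the pyran ring (ring B) by breaking C3–C2 and C4–C4a, leaving an aryl 2-alkenyl ether; this goes back to an aryl ester and to phytol.
- Enabling feature: O1 lies between C2 (ketone oxidation level in the precursor) and C4a, the only unsubstituted ortho carbon of the electron-rich hydroquinone ring (ring A). The unit C4a=C8a–O1=C2(+) is therefore a cationic 2-oxadiene that can take up a nucleophilic acetylene equivalent across C2 and C4a.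
- Forward: the chain comes from natural phytol (ozonolysis, haloform degradation); ester formation and methylenation give the enol ether; ring B forms in one operation in step 6; the sulfur helper and the silyl group are then removed.
- Stereochemistry: C4′ and C8′ come unchanged from natural phytol (C7, C11). C2 is set in step 6 by the chiral counter-anion of the acid catalyst. C4 is a transient stereocentre.

Key step: step 6

Assumption 1: commercial natural phytol is 7R,11R; its E/Z composition is irrelevant because step 1 cleaves the double bond.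
Assumption 2: the sense of induction of the chiral acid in step 6 cannot be predicted with certainty; the enantiomer to be used is the one that a model reaction shows to deliver the drawn configuration.

**Step 1**
Reactants: 1 natural phytol, (2E,7R,11R)-3,7,11,15-tetramethylhexadec-2-en-1-ol
Product: 2 (6R,10R)-6,10,14-trimethylpentadecan-2-one (phytone)
Conditions: O3, CH2Cl2/MeOH, −78 °C; then Me2S, −78 °C to rt
Reagents that add atoms: ozone, [O-][O+]=O
Why: Ozonolysis with reductive work-up cleaves the trisubstituted C2=C3 bond and leaves the remote methyl-bearing stereocentres untouched.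

**Step 2**
Reactants: 2 (6R,10R)-6,10,14-trimethylpentadecan-2-one
Product: 3 (5R,9R)-5,9,13-trimethyltetradecanoic acid
Conditions: Br2, NaOH (forms NaOBr), 1,4-dioxane/H2O, 0 °C to rt; then aq. HCl
Reagents that add atoms: sodium hydroxide, [Na+].[OH-]
Why: Haloform (Lieben) degradation, in which exhaustive bromination takes place at the methyl group (the less hindered and kinetically more acidic α-position) and hydroxide then cleaves the tribromomethyl ketone to the carboxylate.

**Step 3**
Reactants: 4 2,5-dimethylbenzene-1,4-diol (2,5-dimethylhydroquinone)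
Product: 5 4-[(tert-butyldimethylsilyl)oxy]-2,5-dimethylphenol
Conditions: TBSCl (1 equiv), imidazole, DMF, 0 °C to rt; 4 in excess (2.5 equiv)
Reagents that add atoms: tert-butyldimethylsilyl chloride (TBSCl), CC(C)(C)[Si](C)(C)Cl
Why: Statistical monosilylation of a diol whose two hydroxyl groups are equivalent by symmetry, with the excess of 4 keeping the bis-ether low and being recovered.

**Step 4**
Reactants: 3 (5R,9R)-5,9,13-trimethyltetradecanoic acid; 5 4-[(tert-butyldimethylsilyl)oxy]-2,5-dimethylphenol
Product: 6 4-[(tert-butyldimethylsilyl)oxy]-2,5-dimethylphenyl (5R,9R)-5,9,13-trimethyltetradecanoate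
Conditions: DCC, DMAP (cat.), CH2Cl2, 0 °C to rt
Reagents that add atoms: none
Why: Steglich esterification, which acylates a phenol carrying one ortho-methyl group under neutral conditions.

**Step 5**
Reactants: 6 4-[(tert-butyldimethylsilyl)oxy]-2,5-dimethylphenyl (5R,9R)-5,9,13-trimethyltetradecanoate
Product: 7 tert-butyl(2,5-dimethyl-4-{[(6R,10R)-6,10,14-trimethylpentadec-1-en-2-yl]oxy}phenoxy)dimethylsilane
Conditions: Cp2TiMe2 (2.5 equiv), toluene/THF, 65 °C, dark; filtration through basic Al2O3
Reagents that add atoms: dimethyltitanocene (Cp2TiMe2), C[Ti](C)(C1C=CC=C1)C1C=CC=C1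
Why: Petasis methylenation (titanium methylidene, oxatitanacyclobutane, cycloreversion) converts the aryl ester carbonyl into the 1,1-disubstituted enol ether without acid, so the enol ether and the aryl silyl ether survive.

**Step 6**
Reactants: 7 tert-butyl(2,5-dimethyl-4-{[(6R,10R)-6,10,14-trimethylpentadec-1-en-2-yl]oxy}phenoxy)dimethylsilane; 8 phenyl vinyl sulfide
Product: 11 tert-butyldimethyl({(2S)-2,5,8-trimethyl-4-(phenylsulfanyl)-2-[(4R,8R)-4,8,12-trimethyltridecyl]-3,4-dihydro-2H-chromen-6-yl}oxy)silane (both C4 epimers), via O-aryl oxocarbenium ion 9 (not isolated), via thionium ion 10 (not isolated)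
Conditions: HN[P(=NSO2CF3)(O2C20H10Ar2)]2 with Ar = 4-tert-butylphenyl (chiral imidodiphosphorimidate acid of the handedness required for 2S, 5 mol%), 8 (5 equiv), toluene, −40 °C, slow addition of 7; then Et3N
Reagents that add atoms: none
Why: Proposed new method: the confined chiral acid protonates the terminal CH2 of 7 (this carbon becomes the C2 methyl group) to give the O-aryl oxocarbenium ion 9 paired with the chiral anion, the CH2 terminus of 8 adds to C2 of this cationic 2-oxadiene (C4a=C8a–O1=C2; bond C3–C2), and the sulfur-stabilised cation 10 is captured by C4a (bond C4–C4a), the proton lost from C4a returning to the catalyst. The closest known reaction types are the Lewis-acid-mediated oxa-Povarov reaction of aldehyde-derived aryl oxocarbenium ions with alkenes, the chiral-acid Povarov reaction of N-aryl iminium ions with vinyl ethers and enecarbamates (vinyl sulfides being established two-carbon partners in the Lewis-acid version), and confined-acid additions to oxocarbenium ions of methyl alkyl ketones; a ketone-derived O-aryl oxocarbenium ion has not been used in this way, nor enantioselectively. Ring B closes by 6-exo-trig Friedel–Crafts attack of C4a on the thionium carbon C4, so the overall change is a stepwise polar [4+2] annulation. C2 is controlled by the chiral anion, which has to shield the Si face so that C3 enters on the Re face (O > CH2R > CH3) and gives 2S, the discrimination of CH3 from CH2R in the anion pocket being the task that acids of this family solve for 2-butanone-type oxocarbenium ions; C4 forms as an epimer mixture and disappears in step 7. The step needs cross- rather than self-addition (7 is the more basic alkene and the only one protonated, and its slow addition into excess 8 keeps 9 from meeting 7), regiocontrol in the C–C bond formation (sulfur polarises 8 so that CH2 attacks and the charge ends at C4) and a single site of ring closure (C8 carries a methyl group, so C4a is the only free ortho position).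

**Step 7**
Reactants: 11 tert-butyldimethyl({(2S)-2,5,8-trimethyl-4-(phenylsulfanyl)-2-[(4R,8R)-4,8,12-trimethyltridecyl]-3,4-dihydro-2H-chromen-6-yl}oxy)silane
Product: 13 tert-butyldimethyl({(2S)-2,5,8-trimethyl-2-[(4R,8R)-4,8,12-trimethyltridecyl]-2H-chromen-6-yl}oxy)silane, via sulfoxide 12 (not isolated)
Conditions: mCPBA (1.0 equiv), toluene, −40 °C; then Et3N (3 equiv), 80 °C, dark
Reagents that add atoms: none
Why: Chemoselective S-oxidation at low temperature followed by thermal syn-elimination of the benzylic sulfoxide, for which only C3 offers β-hydrogens, unveils the C3=C4 bond without a cation at C4 and at a temperature and in darkness chosen to avoid reversible oxa-6π ring opening of the 2H-chromene, which would scramble C2.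

**Step 8**
Reactants: 13 tert-butyldimethyl({(2S)-2,5,8-trimethyl-2-[(4R,8R)-4,8,12-trimethyltridecyl]-2H-chromen-6-yl}oxy)silane
Product: 14 (2S)-2,5,8-trimethyl-2-[(4R,8R)-4,8,12-trimethyltridecyl]-2H-chromen-6-ol (target)
Conditions: TBAF, AcOH (1:1), THF, 0 °C, argon, dark
Reagents that add atoms: none
Why: Fluoride-mediated cleavage of the aryl silyl ether, buffered with acetic acid so that the air-sensitive phenoxide is protonated at once, leaves C2 and the ring alkene untouched.

**Compound list**
1 | natural phytol, (2E,7R,11R)-3,7,11,15-tetramethylhexadec-2-en-1-ol | OC/C=C(\C)CCC[C@H](C)CCC[C@H](C)CCCC(C)C | starting material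
2 | (6R,10R)-6,10,14-trimethylpentadecan-2-one (phytone) | CC(=O)CCC[C@H](C)CCC[C@H](C)CCCC(C)C | intermediate
3 | (5R,9R)-5,9,13-trimethyltetradecanoic acid | OC(=O)CCC[C@H](C)CCC[C@H](C)CCCC(C)C | intermediate
4 | 2,5-dimethylbenzene-1,4-diol | Cc1cc(O)c(C)cc1O | starting material
5 | 4-[(tert-butyldimethylsilyl)oxy]-2,5-dimethylphenol | Cc1cc(O[Si](C)(C)C(C)(C)C)c(C)cc1O | intermediate
6 | 4-[(tert-butyldimethylsilyl)oxy]-2,5-dimethylphenyl (5R,9R)-5,9,13-trimethyltetradecanoate | Cc1cc(O[Si](C)(C)C(C)(C)C)c(C)cc1OC(=O)CCC[C@H](C)CCC[C@H](C)CCCC(C)C | intermediate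
7 | tert-butyl(2,5-dimethyl-4-{[(6R,10R)-6,10,14-trimethylpentadec-1-en-2-yl]oxy}phenoxy)dimethylsilane | Cc1cc(O[Si](C)(C)C(C)(C)C)c(C)cc1OC(=C)CCC[C@H](C)CCC[C@H](C)CCCC(C)C | intermediate
8 | phenyl vinyl sulfide, (ethenylsulfanyl)benzene | C=CSc1ccccc1 | starting material
9 | O-aryl oxocarbenium ion (not isolated; paired with the catalyst anion), {4-[(tert-butyldimethylsilyl)oxy]-2,5-dimethylphenyl}[(6R,10R)-6,10,14-trimethylpentadecan-2-ylidene]oxonium | Cc1cc(O[Si](C)(C)C(C)(C)C)c(C)cc1[O+]=C(C)CCC[C@H](C)CCC[C@H](C)CCCC(C)C | intermediate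
10 | thionium ion (not isolated), [(3S,7R,11R)-3-{4-[(tert-butyldimethylsilyl)oxy]-2,5-dimethylphenoxy}-3,7,11,15-tetramethylhexadecylidene](phenyl)sulfonium | Cc1cc(O[Si](C)(C)C(C)(C)C)c(C)cc1O[C@@](C)(CCC[C@H](C)CCC[C@H](C)CCCC(C)C)CC=[S+]c1ccccc1 | intermediate
11 | tert-butyldimethyl({(2S)-2,5,8-trimethyl-4-(phenylsulfanyl)-2-[(4R,8R)-4,8,12-trimethyltridecyl]-3,4-dihydro-2H-chromen-6-yl}oxy)silane, both C4 epimers | Cc1cc(O[Si](C)(C)C(C)(C)C)c(C)c2c1O[C@@](C)(CCC[C@H](C)CCC[C@H](C)CCCC(C)C)CC2Sc1ccccc1 | intermediate
12 | sulfoxide (not isolated), {[(2S)-4-(benzenesulfinyl)-2,5,8-trimethyl-2-[(4R,8R)-4,8,12-trimethyltridecyl]-3,4-dihydro-2H-chromen-6-yl]oxy}(tert-butyl)dimethylsilane | Cc1cc(O[Si](C)(C)C(C)(C)C)c(C)c2c1O[C@@](C)(CCC[C@H](C)CCC[C@H](C)CCCC(C)C)CC2S(=O)c1ccccc1 | intermediate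
13 | tert-butyldimethyl({(2S)-2,5,8-trimethyl-2-[(4R,8R)-4,8,12-trimethyltridecyl]-2H-chromen-6-yl}oxy)silane | Cc1cc(O[Si](C)(C)C(C)(C)C)c(C)c2c1O[C@@](C)(CCC[C@H](C)CCC[C@H](C)CCCC(C)C)C=C2 | intermediate
14 | (2S)-2,5,8-trimethyl-2-[(4R,8R)-4,8,12-trimethyltridecyl]-2H-chromen-6-ol | Cc1cc(O)c(C)c2c1O[C@@](C)(CCC[C@H](C)CCC[C@H](C)CCCC(C)C)C=C2 | target

**Totals**
Total step count: 8. Longest linear sequence: 7 (steps 1, 2, 4, 5, 6, 7, 8 from phytol; step 3 is a one-step side branch).

**Steps most likely to fail**

1. Step 6 (Proposed new method). What may go wrong: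
- insufficient discrimination of the two faces of the oxocarbenium ion, whose substituents differ only as CH3 and CH2R;
- self-addition or oligomerisation of the enol ether;
- hydrolysis of the enol ether by adventitious water;
- capture of the thionium ion by a second molecule of the vinyl sulfide instead of ring closure.

If the selectivity is useful but incomplete, the minor 2R epimer is a diastereomer and would have to be removed at the stage of 13 by chromatography on a chiral stationary phase.

Fallback with known chemistry, setting out from 5 and 1 and returning at 13: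
- Phenol 5 is formylated at its only free ortho position (MgCl2, Et3N, paraformaldehyde, MeCN, reflux) to give 5-[(tert-butyldimethylsilyl)oxy]-2-hydroxy-3,6-dimethylbenzaldehyde F1.
- Wittig methylenation (Ph3P=CH2, 2.2 equiv, THF) gives 4-[(tert-butyldimethylsilyl)oxy]-2-ethenyl-3,6-dimethylphenol F2.
- Phytol 1 is converted with methyl chloroformate and pyridine into methyl (2E,7R,11R)-3,7,11,15-tetramethylhexadec-2-en-1-yl carbonate F3.
- Palladium-catalysed asymmetric allylic etherification of the Tsuji–Trost type joins F2 and F3 at the tertiary allyl terminus. Conditions: Pd2(dba)3·CHCl3, the enantiomer of N,N′-(cyclohexane-1,2-diyl)bis[2-(diphenylphosphanyl)benzamide] that gives the S ether, CH2Cl2. The product is tert-butyl(3-ethenyl-2,5-dimethyl-4-{[(3S,7R,11R)-3,7,11,15-tetramethylhexadec-1-en-3-yl]oxy}phenoxy)dimethylsilane F4, so C2 is set in the C–O bond formation.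
- Ring-closing metathesis of F4 (second-generation Grubbs catalyst, RuCl2(=CHPh)(PCy3)(H2IMes), CH2Cl2, 40 °C) closes ring B to 13.

2. Step 5. What may go wrong: incomplete methylenation of the enolisable aryl ester, and hydrolysis or double-bond migration of the acid-sensitive enol ether during isolation.

Fallback, setting out from 2 and 5 and returning at 7 (it bypasses steps 2 and 4):
- Kinetic deprotonation of 2 at the methyl group and O-sulfonylation (KHMDS, PhNTf2, THF, −78 °C) give (6R,10R)-6,10,14-trimethylpentadec-1-en-2-yl trifluoromethanesulfonate F5.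
- Palladium-catalysed C–O coupling of F5 with phenol 5 (Pd2(dba)3, 2-(di-tert-butylphosphanyl)biphenyl, NaOtBu, toluene, 80 °C) gives 7.

3. Step 7. What may go wrong: over-oxidation to the sulfone or oxidation of the electron-rich ring, re-addition of the sulfenic acid to the new alkene, and erosion of the C2 configuration if the elimination needs prolonged heating.

Fallback, setting out from 11 and returning at 13:
- S-Methylation of 11 (MeOTf, 2,6-di-tert-butyl-4-methylpyridine, CH2Cl2, −20 °C) gives [(2S)-6-[(tert-butyldimethylsilyl)oxy]-2,5,8-trimethyl-2-[(4R,8R)-4,8,12-trimethyltridecyl]-3,4-dihydro-2H-chromen-4-yl](methyl)(phenyl)sulfonium trifluoromethanesulfonate F6.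
- Base-induced elimination of thioanisole (DBU, 0 °C to rt) gives 13 in an ionic elimination that needs no heating.

**Further compounds**
F1 | step 6 | 5-[(tert-butyldimethylsilyl)oxy]-2-hydroxy-3,6-dimethylbenzaldehyde | Cc1cc(O[Si](C)(C)C(C)(C)C)c(C)c(C=O)c1O
F2 | step 6 | 4-[(tert-butyldimethylsilyl)oxy]-2-ethenyl-3,6-dimethylphenol | Cc1cc(O[Si](C)(C)C(C)(C)C)c(C)c(C=C)c1O
F3 | step 6 | methyl (2E,7R,11R)-3,7,11,15-tetramethylhexadec-2-en-1-yl carbonate | COC(=O)OC/C=C(\C)CCC[C@H](C)CCC[C@H](C)CCCC(C)C
F4 | step 6 | tert-butyl(3-ethenyl-2,5-dimethyl-4-{[(3S,7R,11R)-3,7,11,15-tetramethylhexadec-1-en-3-yl]oxy}phenoxy)dimethylsilane | C=Cc1c(C)c(O[Si](C)(C)C(C)(C)C)cc(C)c1O[C@@](C)(CCC[C@H](C)CCC[C@H](C)CCCC(C)C)C=C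
F5 | step 5 | (6R,10R)-6,10,14-trimethylpentadec-1-en-2-yl trifluoromethanesulfonate | C=C(OS(=O)(=O)C(F)(F)F)CCC[C@H](C)CCC[C@H](C)CCCC(C)C
F6 | step 7 | [(2S)-6-[(tert-butyldimethylsilyl)oxy]-2,5,8-trimethyl-2-[(4R,8R)-4,8,12-trimethyltridecyl]-3,4-dihydro-2H-chromen-4-yl](methyl)(phenyl)sulfonium trifluoromethanesulfonate | Cc1cc(O[Si](C)(C)C(C)(C)C)c(C)c2c1O[C@@](C)(CCC[C@H](C)CCC[C@H](C)CCCC(C)C)CC2[S+](C)c1ccccc1.[O-]S(=O)(=O)C(F)(F)F
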